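Ring B is disconnected at C4–C4a. The oxygens at C1, C2 and C4 flanking the C3 hydrogen are those of an oxidised naphthalene-1,3-diol, and C4a of ring A lies para to the C7 oxygen. The key step exploits this by letting the ester terminus of a 3-oxobutanoate chain on C8a acylate C4a. One acid-mediated operation forms C4–C4a, closes ring B and, after enolisation, gives the diol that air later oxidises at C1. The precursor is an orsellinate-derived benzene bearing the C5 methyl, C6 ester, C7 methoxy and the keto ester chain. Ring C is attached afterwards through an aryllithium, and the pyranone is closed last.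

Key step: step 6

Remark: zinc reagent 4 (sold as an ether solution) and allylarene 18 are taken as purchased; the target is achiral, and the racemic stereocentres of 21 and 23 are erased in steps 13 and 14.

Step 1
Reactants: 1 methyl orsellinate (methyl 2,4-dihydroxy-6-methylbenzoate)
Product: 2 methyl 2-hydroxy-6-methyl-4-(trifluoromethylsulfonyloxy)benzoate
Conditions: Tf2O (1.05 equiv), pyridine, CH2Cl2, −20 → 0 °C
Reagents that add atoms: trifluoromethanesulfonic anhydride, O=S(=O)(OS(=O)(=O)C(F)(F)F)C(F)(F)F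
Why: Selective O-sulfonylation, because the hydroxyl para to the ester is free while the ortho hydroxyl is hydrogen-bonded to the ester carbonyl and shielded by it, so one equivalent of anhydride should triflate only the para oxygen.

Step 2
Reactants: 2 methyl 2-hydroxy-6-methyl-4-(trifluoromethylsulfonyloxy)benzoate
Product: 3 methyl 2-methoxy-6-methyl-4-(trifluoromethylsulfonyloxy)benzoate
Conditions: MeI, K2CO3, acetone, 56 °C
Reagents that add atoms: iodomethane, CI
Why: Williamson O-methylation of the remaining chelated phenol under carbonate conditions, which an aryl triflate tolerates.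

Step 3
Reactants: 3 methyl 2-methoxy-6-methyl-4-(trifluoromethylsulfonyloxy)benzoate; 4 (2-tert-butoxy-2-oxoethyl)zinc chloride
Product: 5 methyl 4-(2-tert-butoxy-2-oxoethyl)-2-methoxy-6-methylbenzoate
Conditions: Pd2(dba)3 (cat.), XPhos (cat.), THF, 60 °C
Reagents that add atoms: none
Why: Negishi-type α-arylation of a Reformatsky zinc enolate, in which oxidative addition of the unhindered aryl triflate to zerovalent palladium, transmetalation and reductive elimination should give the arylacetate while the neutral zinc reagent spares the methyl ester.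

Step 4
Reactants: 5 methyl 4-(2-tert-butoxy-2-oxoethyl)-2-methoxy-6-methylbenzoate
Product: 6 2-(3-methoxy-4-methoxycarbonyl-5-methylphenyl)acetic acid
Conditions: CF3CO2H, CH2Cl2, rt
Reagents that add atoms: none
Why: Acidolysis of the tert-butyl ester through the tert-butyl cation frees the acid, and the methyl ester and methyl ether are stable to these conditions.

Step 5
Reactants: 6 2-(3-methoxy-4-methoxycarbonyl-5-methylphenyl)acetic acid; 7 potassium ethyl malonate
Product: 10 ethyl 4-(3-methoxy-4-methoxycarbonyl-5-methylphenyl)-3-oxobutanoate, via acyl imidazole 8 (not isolated), via acylmalonic half ester 9 (not isolated)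
Conditions: CDI, THF, rt; then 7, MgCl2, Et3N, MeCN/THF, rt → 40 °C; then aq. HCl
Reagents that add atoms: none
Why: Masamune–Brooks homologation, in which the acyl imidazole C-acylates the magnesium enolate of the malonate half ester and the acylmalonic acid loses CO2 on acidification to give the β-keto ester.

Step 6
Reactants: 10 ethyl 4-(3-methoxy-4-methoxycarbonyl-5-methylphenyl)-3-oxobutanoate
Product: 12 methyl 6,8-dihydroxy-3-methoxy-1-methylnaphthalene-2-carboxylate, via ring B diketone 11 (not isolated)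
Conditions: P2O5 in CH3SO3H (1:10 w/w), dilute, 25–40 °C; then ice water
Reagents that add atoms: none
Why: The strongly acidic, dehydrating medium activates the ethyl ester carbonyl (as its protonated form or a mixed anhydride), C4a of ring A attacks that carbon to form C4–C4a, and loss of ethanol gives diketone 11, which enolises twice to the aromatic diol 12. The closest known reaction type is the intramolecular Friedel–Crafts acylation of 4-aryl-3-oxobutanoates and arylacetylmalonates in strong acid, the classical entry to naphthalene-1,3-diols. Ring B closes in a 6-exo-trig mode, the arene carbon adding to a carbonyl whose C=O bond lies outside the new six-membered ring. No stereocentre is formed. The step needs attack at C4a and not at C8: C4a is para to the C7 methoxy group, whereas C8 is ortho to it and is screened by the O-methyl group, which the flanking C6 ester turns toward C8; the ester is meta to both carbons and does not discriminate. The hindered C6 methyl ester cannot reach any ring carbon intramolecularly and should pass through as a spectator.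

Step 7
Reactants: 12 methyl 6,8-dihydroxy-3-methoxy-1-methylnaphthalene-2-carboxylate
Product: 13 methyl 6-hydroxy-3-methoxy-1-methyl-5,8-dioxo-5,8-dihydronaphthalene-2-carboxylate
Conditions: O2 (1 atm), K2CO3, MeOH, rt; then aq. HCl
Reagents that add atoms: dioxygen, O=O
Why: Base-mediated autoxidation of a naphthalene-1,3-diol, in which the electron-rich dianion is oxygenated by O2 at C1 (the free α-carbon ortho to the C2 oxygen and para to the C4 oxygen) and the hydroperoxide loses water to give the 2-hydroxy-1,4-naphthoquinone.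

Step 8
Reactants: 13 methyl 6-hydroxy-3-methoxy-1-methyl-5,8-dioxo-5,8-dihydronaphthalene-2-carboxylate
Product: 15 methyl 3,5,6,8-tetramethoxy-1-methylnaphthalene-2-carboxylate, via naphthalenetriol 14 (not isolated)
Conditions: Na2S2O4, Bu4NBr (cat.), THF/H2O, rt, N2; then aq. KOH, Me2SO4, rt
Reagents that add atoms: dimethyl sulfate, COS(=O)(=O)OC
Why: Reductive methylation, in which dithionite reduces the quinone to the naphthalene-1,2,4-triol and phase-transfer Williamson methylation traps it in the same flask before it can reoxidise, so the quinone is carried on as a robust trimethoxynaphthalene.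

Step 9
Reactants: 15 methyl 3,5,6,8-tetramethoxy-1-methylnaphthalene-2-carboxylate
Product: 16 (3,5,6,8-tetramethoxy-1-methylnaphthalen-2-yl)methanol
Conditions: LiAlH4, THF, 0 → 65 °C; then H2O, aq. NaOH
Reagents that add atoms: none
Why: Hydride reduction with LiAlH4 of the hindered ester, the only reducible group present, gives the benzylic alcohol.

Step 10
Reactants: 16 (3,5,6,8-tetramethoxy-1-methylnaphthalen-2-yl)methanol
Product: 17 3,5,6,8-tetramethoxy-1-methylnaphthalene-2-carbaldehyde
Conditions: Dess–Martin periodinane, NaHCO3, CH2Cl2, rt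
Reagents that add atoms: none
Why: Dess–Martin oxidation of a primary benzylic alcohol stops at the aldehyde under buffered conditions that the electron-rich naphthalene tolerates.

Step 11
Reactants: 18 1-allyl-3,5-dimethoxybenzene
Product: 19 2-bromo-1,5-dimethoxy-3-(prop-2-en-1-yl)benzene
Conditions: NBS, MeCN, 0 °C, dark
Reagents that add atoms: N-bromosuccinimide, O=C1CCC(=O)N1Br
Why: Electrophilic aromatic bromination of the strongly activated ring should occur at the carbon ortho to the allyl group and para to a methoxy group (the two such carbons are equivalent), faster than any ionic reaction at the alkene.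

Step 12
Reactants: 19 2-bromo-1,5-dimethoxy-3-(prop-2-en-1-yl)benzene; 17 3,5,6,8-tetramethoxy-1-methylnaphthalene-2-carbaldehyde
Product: 21 [2,4-dimethoxy-6-(prop-2-en-1-yl)phenyl](3,5,6,8-tetramethoxy-1-methylnaphthalen-2-yl)methanol (racemic), via aryllithium 20 (not isolated)
Conditions: 19, n-BuLi, THF, −78 °C; then 17, −78 → 0 °C; then aq. NH4Cl
Reagents that add atoms: none
Why: Bromine–lithium exchange followed by 1,2-addition of the aryllithium to the aldehyde joins ring C to C6 as a diarylcarbinol, whose new stereocentre forms as a racemate and is removed in step 13.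

Step 13
Reactants: 21 [2,4-dimethoxy-6-(prop-2-en-1-yl)phenyl](3,5,6,8-tetramethoxy-1-methylnaphthalen-2-yl)methanol
Product: 22 [2,4-dimethoxy-6-(prop-2-en-1-yl)phenyl](3,5,6,8-tetramethoxy-1-methylnaphthalen-2-yl)methanone
Conditions: Dess–Martin periodinane, NaHCO3, CH2Cl2, rt
Reagents that add atoms: none
Why: Dess–Martin oxidation of the doubly benzylic secondary alcohol gives the tetra-ortho-substituted benzophenone, the allyl group being inert to the reagent.

Step 14
Reactants: 22 [2,4-dimethoxy-6-(prop-2-en-1-yl)phenyl](3,5,6,8-tetramethoxy-1-methylnaphthalen-2-yl)methanone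
Product: 24 2-[3,5-dimethoxy-2-(3,5,6,8-tetramethoxy-1-methylnaphthalene-2-carbonyl)phenyl]acetaldehyde, via diol 23 (not isolated)
Conditions: OsO4 (cat.), NaIO4, 2,6-lutidine, dioxane/H2O, rt
Reagents that add atoms: osmium tetroxide, O=[Os](=O)(=O)=O (catalytic oxygen carrier); sodium periodate, [Na+].[O-]I(=O)(=O)=O (terminal oxidant)
Why: Lemieux–Johnson cleavage, in which catalytic dihydroxylation of the terminal alkene and periodate scission of the diol give the arylacetaldehyde without touching the methoxy arenes or the ketone.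

Step 15
Reactants: 24 2-[3,5-dimethoxy-2-(3,5,6,8-tetramethoxy-1-methylnaphthalene-2-carbonyl)phenyl]acetaldehyde
Product: 25 2-[3,5-dimethoxy-2-(3,5,6,8-tetramethoxy-1-methylnaphthalene-2-carbonyl)phenyl]acetic acid
Conditions: NaClO2, NaH2PO4, 2-methyl-2-butene (excess), t-BuOH/H2O, 0 °C → rt
Reagents that add atoms: sodium chlorite, [Na+].[O-]Cl=O
Why: Pinnick oxidation converts the aldehyde to the acid, the alkene scavenger removing HOCl before it can chlorinate the electron-rich rings.

Step 16
Reactants: 25 2-[3,5-dimethoxy-2-(3,5,6,8-tetramethoxy-1-methylnaphthalene-2-carbonyl)phenyl]acetic acid; 26 2,2,6-trimethyl-4H-1,3-dioxin-4-one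
Product: 29 6-{3-[3,5-dimethoxy-2-(3,5,6,8-tetramethoxy-1-methylnaphthalene-2-carbonyl)phenyl]-2-oxopropyl}-2,2-dimethyl-4H-1,3-dioxin-4-one, via acyl imidazole 27 (not isolated), via lithium dienolate 28 (not isolated)
Conditions: 25, CDI, THF, rt; separately 26, LiN(SiMe3)2 (3 equiv each), THF, −78 °C; combine at −78 → −40 °C; then aq. NH4Cl
Reagents that add atoms: none
Why: Crossed Claisen-type C-acylation, in which the vinylogous lithium dienolate attacks the acyl imidazole through its γ-carbon, excess dienolate absorbs the acidic proton of the product, and the tetra-ortho-substituted diaryl ketone is too shielded to be attacked.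

Step 17
Reactants: 29 6-{3-[3,5-dimethoxy-2-(3,5,6,8-tetramethoxy-1-methylnaphthalene-2-carbonyl)phenyl]-2-oxopropyl}-2,2-dimethyl-4H-1,3-dioxin-4-one
Product: 31 6-{[3,5-dimethoxy-2-(3,5,6,8-tetramethoxy-1-methylnaphthalene-2-carbonyl)phenyl]methyl}-4-hydroxy-2H-pyran-2-one, via acylketene 30 (not isolated)
Conditions: toluene, 110 °C
Reagents that add atoms: none
Why: Thermal retro-[4+2] fragmentation of the dioxinone releases acetone and an acylketene, which the enol oxygen of the neighbouring ketone captures intramolecularly to give the 4-hydroxy-2-pyranone.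

Step 18
Reactants: 31 6-{[3,5-dimethoxy-2-(3,5,6,8-tetramethoxy-1-methylnaphthalene-2-carbonyl)phenyl]methyl}-4-hydroxy-2H-pyran-2-one
Product: 33 CNP0141484.0, via hexaphenol 32 (not isolated)
Conditions: BBr3 (excess), CH2Cl2, −78 °C → rt; then H2O, 0 °C; then air, EtOAc/pH 7 phosphate buffer, rt
Reagents that add atoms: none
Why: Lewis acid ether cleavage with BBr3 removes all six aryl methyl groups, and the liberated naphthalene-1,2,4-triol is oxidised spontaneously by air to the 2-hydroxy-1,4-naphthoquinone, so deprotection and quinone formation occur in one operation.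

Compound list
1 | methyl orsellinate (methyl 2,4-dihydroxy-6-methylbenzoate) | COC(=O)c1c(C)cc(O)cc1O | starting material
2 | methyl 2-hydroxy-6-methyl-4-(trifluoromethylsulfonyloxy)benzoate | COC(=O)c1c(C)cc(OS(=O)(=O)C(F)(F)F)cc1O | intermediate
3 | methyl 2-methoxy-6-methyl-4-(trifluoromethylsulfonyloxy)benzoate | COC(=O)c1c(C)cc(OS(=O)(=O)C(F)(F)F)cc1OC | intermediate
4 | (2-tert-butoxy-2-oxoethyl)zinc chloride | CC(C)(C)OC(=O)C[Zn]Cl | starting material
5 | methyl 4-(2-tert-butoxy-2-oxoethyl)-2-methoxy-6-methylbenzoate | COC(=O)c1c(C)cc(CC(=O)OC(C)(C)C)cc1OC | intermediate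
6 | 2-(3-methoxy-4-methoxycarbonyl-5-methylphenyl)acetic acid | COC(=O)c1c(C)cc(CC(=O)O)cc1OC | intermediate
7 | potassium ethyl malonate (potassium 3-ethoxy-3-oxopropanoate) | CCOC(=O)CC(=O)[O-].[K+] | starting material
8 | methyl 4-[2-(imidazol-1-yl)-2-oxoethyl]-2-methoxy-6-methylbenzoate (acyl imidazole) | COC(=O)c1c(C)cc(CC(=O)n2ccnc2)cc1OC | intermediate (not isolated)
9 | 2-ethoxycarbonyl-4-(3-methoxy-4-methoxycarbonyl-5-methylphenyl)-3-oxobutanoic acid (present as its magnesium chelate; racemic, enolisable) | CCOC(=O)C(C(=O)O)C(=O)Cc1cc(C)c(C(=O)OC)c(OC)c1 | intermediate (not isolated)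
10 | ethyl 4-(3-methoxy-4-methoxycarbonyl-5-methylphenyl)-3-oxobutanoate | CCOC(=O)CC(=O)Cc1cc(C)c(C(=O)OC)c(OC)c1 | intermediate
11 | methyl 3-methoxy-1-methyl-6,8-dioxo-5,6,7,8-tetrahydronaphthalene-2-carboxylate (ring B diketone) | Cc1c(C(=O)OC)c(OC)cc2CC(=O)CC(=O)c12 | intermediate (not isolated)
12 | methyl 6,8-dihydroxy-3-methoxy-1-methylnaphthalene-2-carboxylate | Cc1c(C(=O)OC)c(OC)cc2cc(O)cc(O)c12 | intermediate
13 | methyl 6-hydroxy-3-methoxy-1-methyl-5,8-dioxo-5,8-dihydronaphthalene-2-carboxylate | Cc1c(C(=O)OC)c(OC)cc2c1C(=O)C=C(O)C2=O | intermediate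
14 | methyl 5,6,8-trihydroxy-3-methoxy-1-methylnaphthalene-2-carboxylate | Cc1c(C(=O)OC)c(OC)cc2c(O)c(O)cc(O)c12 | intermediate (not isolated)
15 | methyl 3,5,6,8-tetramethoxy-1-methylnaphthalene-2-carboxylate | Cc1c(C(=O)OC)c(OC)cc2c(OC)c(OC)cc(OC)c12 | intermediate
16 | (3,5,6,8-tetramethoxy-1-methylnaphthalen-2-yl)methanol | Cc1c(CO)c(OC)cc2c(OC)c(OC)cc(OC)c12 | intermediate
17 | 3,5,6,8-tetramethoxy-1-methylnaphthalene-2-carbaldehyde | Cc1c(C=O)c(OC)cc2c(OC)c(OC)cc(OC)c12 | intermediate
18 | 1-allyl-3,5-dimethoxybenzene (1,3-dimethoxy-5-(prop-2-en-1-yl)benzene) | C=CCc1cc(OC)cc(OC)c1 | starting material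
19 | 2-bromo-1,5-dimethoxy-3-(prop-2-en-1-yl)benzene | C=CCc1cc(OC)cc(OC)c1Br | intermediate
20 | [2,4-dimethoxy-6-(prop-2-en-1-yl)phenyl]lithium | [Li]c1c(CC=C)cc(OC)cc1OC | intermediate (not isolated)
21 | [2,4-dimethoxy-6-(prop-2-en-1-yl)phenyl](3,5,6,8-tetramethoxy-1-methylnaphthalen-2-yl)methanol (racemic) | Cc1c(C(O)c3c(CC=C)cc(OC)cc3OC)c(OC)cc2c(OC)c(OC)cc(OC)c12 | intermediate
22 | [2,4-dimethoxy-6-(prop-2-en-1-yl)phenyl](3,5,6,8-tetramethoxy-1-methylnaphthalen-2-yl)methanone | Cc1c(C(=O)c3c(CC=C)cc(OC)cc3OC)c(OC)cc2c(OC)c(OC)cc(OC)c12 | intermediate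
23 | [2-(2,3-dihydroxypropyl)-4,6-dimethoxyphenyl](3,5,6,8-tetramethoxy-1-methylnaphthalen-2-yl)methanone (racemic) | Cc1c(C(=O)c3c(CC(O)CO)cc(OC)cc3OC)c(OC)cc2c(OC)c(OC)cc(OC)c12 | intermediate (not isolated)
24 | 2-[3,5-dimethoxy-2-(3,5,6,8-tetramethoxy-1-methylnaphthalene-2-carbonyl)phenyl]acetaldehyde | Cc1c(C(=O)c3c(CC=O)cc(OC)cc3OC)c(OC)cc2c(OC)c(OC)cc(OC)c12 | intermediate
25 | 2-[3,5-dimethoxy-2-(3,5,6,8-tetramethoxy-1-methylnaphthalene-2-carbonyl)phenyl]acetic acid | Cc1c(C(=O)c3c(CC(=O)O)cc(OC)cc3OC)c(OC)cc2c(OC)c(OC)cc(OC)c12 | intermediate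
26 | 2,2,6-trimethyl-4H-1,3-dioxin-4-one | CC1=CC(=O)OC(C)(C)O1 | starting material
27 | 2-[3,5-dimethoxy-2-(3,5,6,8-tetramethoxy-1-methylnaphthalene-2-carbonyl)phenyl]-1-(imidazol-1-yl)ethan-1-one (acyl imidazole) | Cc1c(C(=O)c3c(CC(=O)n4ccnc4)cc(OC)cc3OC)c(OC)cc2c(OC)c(OC)cc(OC)c12 | intermediate (not isolated)
28 | lithium 2,2-dimethyl-6-methylidene-6H-1,3-dioxin-4-olate (lithium dienolate of 26) | C=C1C=C([O-])OC(C)(C)O1.[Li+] | intermediate (not isolated)
29 | 6-{3-[3,5-dimethoxy-2-(3,5,6,8-tetramethoxy-1-methylnaphthalene-2-carbonyl)phenyl]-2-oxopropyl}-2,2-dimethyl-4H-1,3-dioxin-4-one | Cc1c(C(=O)c3c(CC(=O)CC4=CC(=O)OC(C)(C)O4)cc(OC)cc3OC)c(OC)cc2c(OC)c(OC)cc(OC)c12 | intermediate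
30 | 6-[3,5-dimethoxy-2-(3,5,6,8-tetramethoxy-1-methylnaphthalene-2-carbonyl)phenyl]-3,5-dioxohex-1-en-1-one (acylketene) | Cc1c(C(=O)c3c(CC(=O)CC(=O)C=C=O)cc(OC)cc3OC)c(OC)cc2c(OC)c(OC)cc(OC)c12 | intermediate (not isolated)
31 | 6-{[3,5-dimethoxy-2-(3,5,6,8-tetramethoxy-1-methylnaphthalene-2-carbonyl)phenyl]methyl}-4-hydroxy-2H-pyran-2-one | Cc1c(C(=O)c3c(Cc4cc(O)cc(=O)o4)cc(OC)cc3OC)c(OC)cc2c(OC)c(OC)cc(OC)c12 | intermediate
32 | 6-{[3,5-dihydroxy-2-(3,5,6,8-tetrahydroxy-1-methylnaphthalene-2-carbonyl)phenyl]methyl}-4-hydroxy-2H-pyran-2-one (hexaphenol) | Cc1c(C(=O)c3c(Cc4cc(O)cc(=O)o4)cc(O)cc3O)c(O)cc2c(O)c(O)cc(O)c12 | intermediate (not isolated)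
33 | CNP0141484.0: 6-{[3,5-dihydroxy-2-(3,6-dihydroxy-1-methyl-5,8-dioxo-5,8-dihydronaphthalene-2-carbonyl)phenyl]methyl}-4-hydroxy-2H-pyran-2-one | Cc1c(C(=O)c2c(O)cc(O)cc2Cc2cc(O)cc(=O)o2)c(O)cc2c1C(=O)C=C(O)C2=O | target

Total step count: 18. Longest linear sequence: 17 steps (steps 1–10 and 12–18 from methyl orsellinate 1); step 11 prepares the ring C bromide 19.

Steps most likely to fail

Step 6. Ring closure may occur at C8 as well as at C4a. The hindered C6 ester may ionise in the strong acid and be lost on work-up. The electron-rich diol, once formed, may be acylated by unreacted keto ester. The fallback reverses the polarity of the closure and sets out from acid 6, returning at 12. Ring bromination with NBS in MeCN, which for an anisole of this type goes para to the methoxy group and can be checked on an isolable compound, should give 2-(2-bromo-5-methoxy-4-methoxycarbonyl-3-methylphenyl)acetic acid F1. A Dakin–West reaction (Ac2O, 1-methylimidazole) converts the arylacetic acid into the methyl ketone methyl 3-bromo-6-methoxy-2-methyl-4-(2-oxopropyl)benzoate F2. Palladium-catalysed methoxycarbonylation (Pd(OAc)2, Xantphos, CO, MeOH, Et3N) places the future C4 on C4a as an ester, giving dimethyl 4-methoxy-2-methyl-6-(2-oxopropyl)benzene-1,3-dicarboxylate F3. NaOMe in MeOH then closes ring B by an intramolecular Claisen condensation of the methyl ketone enolate onto that ester and gives 12 after acidification.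

Step 16. The basic dienolate may remove a benzylic α-proton of the acyl imidazole faster than it adds to the carbonyl, returning acid 25 on work-up, and part of the dienolate may be acylated on oxygen. The fallback avoids an enolisable acyl donor and sets out from aldehyde 24, returning at 29. Dioxinone 26 is converted with LiN(SiMe3)2 and Me3SiCl into the silyl dienol ether 2,2-dimethyl-6-methylidene-4-(trimethylsilyloxy)-6H-1,3-dioxine F4. A vinylogous Mukaiyama aldol addition of F4 to 24 (BF3·OEt2, CH2Cl2, −78 °C) should give the racemic alcohol 6-{3-[3,5-dimethoxy-2-(3,5,6,8-tetramethoxy-1-methylnaphthalene-2-carbonyl)phenyl]-2-hydroxypropyl}-2,2-dimethyl-4H-1,3-dioxin-4-one F5. Dess–Martin oxidation of F5 gives 29.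

Step 18. Cleavage of six ethers may stall at partly methylated stages, long exposure to the Lewis acid may degrade the hydroxypyranone, and air oxidation of the hexaphenol may not stop cleanly at the hydroxyquinone. The fallback sets the quinone with a separate oxidant before the pyranone exists; it sets out from 29 and returns at 33. (NH4)2Ce(NO3)6 in MeCN/H2O at 0 °C oxidatively demethylates the 1,2,4-trimethoxynaphthalene to the methoxyquinone 6-{3-[3,5-dimethoxy-2-(3,6-dimethoxy-1-methyl-5,8-dioxo-5,8-dihydronaphthalene-2-carbonyl)phenyl]-2-oxopropyl}-2,2-dimethyl-4H-1,3-dioxin-4-one F6. Heating in toluene at 110 °C gives the pyranone 6-{[3,5-dimethoxy-2-(3,6-dimethoxy-1-methyl-5,8-dioxo-5,8-dihydronaphthalene-2-carbonyl)phenyl]methyl}-4-hydroxy-2H-pyran-2-one F7. BBr3 in CH2Cl2 then has only four ethers to cleave (the vinylogous ester on C2, the C7 ether and the two ring C ethers) and gives 33 without a final oxidation.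

Further compounds
F1 | step 6 | 2-(2-bromo-5-methoxy-4-methoxycarbonyl-3-methylphenyl)acetic acid | COC(=O)c1c(C)c(Br)c(CC(=O)O)cc1OC
F2 | step 6 | methyl 3-bromo-6-methoxy-2-methyl-4-(2-oxopropyl)benzoate | COC(=O)c1c(C)c(Br)c(CC(C)=O)cc1OC
F3 | step 6 | dimethyl 4-methoxy-2-methyl-6-(2-oxopropyl)benzene-1,3-dicarboxylate | COC(=O)c1c(C)c(C(=O)OC)c(CC(C)=O)cc1OC
F4 | step 16 | 2,2-dimethyl-6-methylidene-4-(trimethylsilyloxy)-6H-1,3-dioxine | C=C1C=C(O[Si](C)(C)C)OC(C)(C)O1
F5 | step 16 | 6-{3-[3,5-dimethoxy-2-(3,5,6,8-tetramethoxy-1-methylnaphthalene-2-carbonyl)phenyl]-2-hydroxypropyl}-2,2-dimethyl-4H-1,3-dioxin-4-one (racemic) | Cc1c(C(=O)c3c(CC(O)CC4=CC(=O)OC(C)(C)O4)cc(OC)cc3OC)c(OC)cc2c(OC)c(OC)cc(OC)c12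
F6 | step 18 | 6-{3-[3,5-dimethoxy-2-(3,6-dimethoxy-1-methyl-5,8-dioxo-5,8-dihydronaphthalene-2-carbonyl)phenyl]-2-oxopropyl}-2,2-dimethyl-4H-1,3-dioxin-4-one | Cc1c(C(=O)c3c(CC(=O)CC4=CC(=O)OC(C)(C)O4)cc(OC)cc3OC)c(OC)cc2C(=O)C(OC)=CC(=O)c12
F7 | step 18 | 6-{[3,5-dimethoxy-2-(3,6-dimethoxy-1-methyl-5,8-dioxo-5,8-dihydronaphthalene-2-carbonyl)phenyl]methyl}-4-hydroxy-2H-pyran-2-one | Cc1c(C(=O)c3c(Cc4cc(O)cc(=O)o4)cc(OC)cc3OC)c(OC)cc2C(=O)C(OC)=CC(=O)c12
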